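Locants follow the target chain (C1 = alkyne CH, C15 = methyl). Everything rests on disconnecting C6–C7 and C8–C9, the two bonds flanking the C7–C8 unit of the oxocane (ring B). Both are made at once by a Prins–pinacol rearrangement of the cyclic acetal of a vinyl 1,2-diol (C4–C8) with an α-benzoyloxy aldehyde (C9–C15). The step exploits the O–C6–C7(O)–C8–C9–O array of ring B, folding it into a temporary 3-acetyl oxolane (ring C) whose oxygen sits on C6 and C9. Later a bromonium-triggered ring expansion moves that oxygen to C12, Baeyer–Villiger oxidation converts acetyl into the C7 oxygen, and epoxide opening closes the oxolane (ring A).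

Key step: step 5

Remark on numbering: chain locants are HC1≡C2–C3HBr–C4H(O)–C5H2–C6H(O)–C7H(O)–C8H2–C9H(OAc)–C10HBr–C11H2–C12H(O)–C13HBr–C14H2–C15H3; ring A = oxolane (O, C4–C7), ring B = oxocane (O, C6–C12), ring C = temporary oxolane (O, C6–C9).
Assumption: (E)-hept-4-enal (1) and 3-[(tert-butyldiphenylsilyl)oxy]propanal (3) are purchased; the L-fructose-derived Shi ketone is used as a reagent.

Step 1
Reactants: 1 (E)-hept-4-enal
Product: 2 (2R,4E)-2-(benzoyloxy)hept-4-enal
Conditions: (PhCO2)2, (R)-2-(triphenylmethyl)pyrrolidine (10 mol%), hydroquinone (10 mol%), THF, 0 °C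
Reagents that add atoms: dibenzoyl peroxide O=C(OOC(=O)c1ccccc1)c1ccccc1
Why: Organocatalytic α-benzoyloxylation of an aldehyde: the enamine of 1 attacks the peroxide O–O bond on the face opposite the trityl group, which should set C10 as R, while the isolated alkene is inert.

Step 2
Reactants: 3 3-[(tert-butyldiphenylsilyl)oxy]propanal
Product: 4 rac-5-[(tert-butyldiphenylsilyl)oxy]-2-methylpent-1-en-3-ol
Conditions: CH2=C(CH3)MgBr, THF, −78 → 0 °C; then aq. NH4Cl
Reagents that add atoms: isopropenylmagnesium bromide CC(=C)[Mg]Br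
Why: Grignard 1,2-addition to the aldehyde should give the racemic 2-methylallylic alcohol, the substrate class that the next step resolves.

Step 3
Reactants: 4 rac-allylic alcohol
Product: 5 (1S)-3-[(tert-butyldiphenylsilyl)oxy]-1-[(2R)-2-methyloxiran-2-yl]propan-1-ol
Conditions: Ti(OCHMe2)4, L-(+)-diisopropyl tartrate, t-BuOOH (0.5 equiv), 4 Å molecular sieves, CH2Cl2, −20 °C
Reagents that add atoms: tert-butyl hydroperoxide CC(C)(C)OO
Why: Sharpless kinetic resolution: with the L-(+)-tartrate the 3S enantiomer of 4 should be epoxidized much faster and anti to the carbinol substituent, which fixes C6 as S (the epoxide carbon loses its stereocenter in step 5), and the slow 3R alcohol is separated.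

Step 4
Reactants: 5 epoxy alcohol
Product: 6 (3R,4S)-6-[(tert-butyldiphenylsilyl)oxy]-3-methylhex-1-ene-3,4-diol
Conditions: Me3SI, n-BuLi, THF, −10 °C → rt
Reagents that add atoms: trimethylsulfonium iodide C[S+](C)C.[I-]
Why: One-carbon homologation of an epoxide to an allylic alcohol: dimethylsulfonium methylide opens the terminal epoxide at CH2 and the resulting oxido sulfonium salt eliminates Me2S, giving the vinyl carbinol without touching C6.

Step 5
Reactants: 6 (3R,4S)-diol; 2 (2R)-aldehyde
Product: 8 all-cis ring C ketone (6S,7S,9S,10R), via dioxolane acetal 7 (not isolated)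
Conditions: TsOH·H2O (cat.), MgSO4, CH2Cl2, 0 °C → rt; then SnCl4, CH2Cl2, −78 → −20 °C
Reagents that add atoms: none
Why: SnCl4 opens acetal 7 at the tertiary C–O bond to the (E)-oxocarbenium ion C9=O+–C6; the vinyl group attacks it through a six-membered chair (Prins closure, new bond C8–C9) and the cation left at C7 is quenched by a 1,2-shift of C6 from the carbinol carbon to C7 (pinacol step, new bond C6–C7), which turns the carbinol carbon into the acetyl C=O. This is the Prins–pinacol rearrangement of allylic diol acetals to 3-acyl oxolanes. Ring C is closed by the two C–C bonds alone: a 6-endo-trig closure to an oxanyl cation followed by ring contraction, with no new C–O bond. C9 is set by the chair in which the C10 chain and the C6 substituent are both equatorial (2,5-cis to C6), C6 migrates with retention, and C7 is set by migration onto the face of the cation syn to C6, so the all-cis ketone should result. The step needs the vinyl group to win the oxocarbenium ion over the remote C12=C13 alkene and the C10 benzoate: only the vinyl group reaches C9 through a six-membered chair, and the shift is driven by C=O formation.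

Step 6
Reactants: 8 all-cis ring C ketone
Product: 9 7-epi ring C ketone (6S,7R,9S,10R)
Conditions: DBU (0.2 equiv), CH2Cl2, 0 °C → rt
Reagents that add atoms: none
Why: Base-mediated epimerization α to the ketone under thermodynamic control should move the C7 acetyl group trans to the C6 side chain, the configuration that the ring A fusion needs, the mild base being chosen to avoid retro-oxa-Michael opening of ring C.

Step 7
Reactants: 9 trans ring C ketone
Product: 12 ring B ketone (6S,7R,9R,10S,12R,13S) with 9-benzoate and 10- and 13-bromides, via bicyclic oxonium ion 10 (not isolated), via dioxolanylium ion 11 (not isolated)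
Conditions: [Et2SBr][SbCl5Br] (1.2 equiv), MeNO2, −25 °C; then n-Bu4NBr (3 equiv), −25 → 0 °C
Reagents that add atoms: bromodiethylsulfonium bromopentachloroantimonate CC[S+](Br)CC.Cl[Sb-](Cl)(Cl)(Cl)(Cl)Br; tetrabutylammonium bromide CCCC[N+](CCCC)(CCCC)CCCC.[Br-]
Why: Proposed new method: the bromonium ion on C12=C13 is opened 5-exo by the ring C oxygen (anti addition across the E-alkene sets C12 and C13, the bromopropyl group lying on the convex face of oxonium ion 10), the C10 benzoate on that same face then attacks the bridgehead C9 from the rear (inversion at C9, expansion to ring B) to give the trans-fused 2-phenyl-1,3-dioxolan-2-ylium ion 11, and bromide opens 11 at C10 with inversion because the rear of C9 is screened by the transannular ring B oxygen; the closest known reactions are the bromonium-induced ring expansion of oxolanes to oxocanes ended by an internal carbonate and the bromide opening of 1,3-dioxolan-2-ylium ions to vicinal bromo esters (Hanessian–Hullar type).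

Step 8
Reactants: 12 ring B ketone
Product: 13 ring B 7-acetate 9-benzoate (6S,7R,9R,10S,12R,13S)
Conditions: mCPBA, CH2Cl2, rt
Reagents that add atoms: 3-chloroperbenzoic acid OOC(=O)c1cccc(Cl)c1
Why: Baeyer–Villiger oxidation: the secondary C7 should migrate in preference to methyl and with retention, so the acetyl group becomes the C7 acetate, and no alkene is left to compete.

Step 9
Reactants: 13 silyl ether
Product: 14 C4 primary alcohol
Conditions: n-Bu4NF, AcOH, THF, 0 °C → rt
Reagents that add atoms: none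
Why: Fluoride-mediated desilylation frees the primary C4 hydroxyl, the acetic acid buffer keeping both esters in place and suppressing base-induced loss of HBr.

Step 10
Reactants: 14 C4 alcohol
Product: 15 C4 aldehyde
Conditions: Dess–Martin periodinane, CH2Cl2, 0 °C → rt
Reagents that add atoms: none
Why: Dess–Martin oxidation of the primary alcohol under neutral conditions should spare the esters and bromides and avoid β-elimination of the β-alkoxy aldehyde.

Step 11
Reactants: 15 C4 aldehyde
Product: 16 (3E)-1-trimethylsilyl enyne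
Conditions: (EtO)2P(O)CH2C≡CSiMe3, LiN(SiMe3)2, THF, −78 → 0 °C
Reagents that add atoms: diethyl [3-(trimethylsilyl)prop-2-yn-1-yl]phosphonate CCOP(=O)(CC#C[Si](C)(C)C)OCC
Why: Horner–Wadsworth–Emmons olefination with the propargyl phosphonate anion adds C1–C3 and should give the conjugated enyne with E geometry at C3=C4.

Step 12
Reactants: 16 (3E)-enyne
Product: 17 (3S,4S)-epoxide
Conditions: L-fructose-derived Shi ketone (0.3 equiv), KHSO5 (as 2KHSO5·KHSO4·K2SO4), K2CO3, n-Bu4NHSO4, MeCN/CH2(OMe)2/aq. buffer pH 10.5, 0 °C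
Reagents that add atoms: potassium peroxymonosulfate [K+].[O-]S(=O)(=O)OO
Why: Shi epoxidation: the chiral dioxirane transfers oxygen to the E-enyne through the spiro transition state, and this enantiomer of the ketone should deliver it to the face that gives the (3S,4S)-epoxide (reagent control).

Step 13
Reactants: 17 (3S,4S)-epoxide
Product: 19 ring A/ring B diol (3S,4R,6S,7R,9R,10S,12R,13S), via epoxy diol 18 (not isolated)
Conditions: K2CO3, MeOH, 0 °C → rt; then camphorsulfonic acid (cat.), CH2Cl2, rt
Reagents that add atoms: none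
Why: Methanolysis removes the acetate, the benzoate and the alkynyl silyl group, and the free C7 hydroxyl then opens the epoxide at C4 in 5-exo mode with inversion (epoxide-opening cycloetherification), which closes ring A trans-fused to ring B, sets C4 as R and leaves the 3S propargylic alcohol.

Step 14
Reactants: 19 diol
Product: 20 (3R)-propargylic bromide with free C9 hydroxyl
Conditions: PPh3, CBr4, CH2Cl2, −20 → 0 °C
Reagents that add atoms: carbon tetrabromide BrC(Br)(Br)Br
Why: Appel reaction: the unhindered propargylic C3 hydroxyl is activated and displaced by bromide with inversion (3S to 3R), while the ring hydroxyl at C9, flanked by the C10 bromide, should react much more slowly at this temperature.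

Step 15
Reactants: 20 bromo alcohol
Product: 21 target, (3R,4R,6S,7R,9R,10S,12R,13S)-9-acetoxy-3,10,13-tribromo-4,7:6,12-diepoxypentadec-1-yne
Conditions: Ac2O, pyridine, DMAP (cat.), CH2Cl2, 0 °C
Reagents that add atoms: acetic anhydride CC(=O)OC(C)=O
Why: Acylation of the remaining secondary C9 hydroxyl with retention installs the acetate and completes the target.

Compound list
1 | (E)-hept-4-enal | CC/C=C/CCC=O | starting material
2 | (2R,4E)-2-(benzoyloxy)hept-4-enal | O=C[C@H](OC(=O)c1ccccc1)C/C=C/CC | intermediate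
3 | 3-[(tert-butyldiphenylsilyl)oxy]propanal | CC(C)(C)[Si](c1ccccc1)(c1ccccc1)OCCC=O | starting material
4 | rac-5-[(tert-butyldiphenylsilyl)oxy]-2-methylpent-1-en-3-ol | CC(C)(C)[Si](c1ccccc1)(c1ccccc1)OCCC(O)C(C)=C | intermediate
5 | (1S)-3-[(tert-butyldiphenylsilyl)oxy]-1-[(2R)-2-methyloxiran-2-yl]propan-1-ol | CC(C)(C)[Si](c1ccccc1)(c1ccccc1)OCC[C@H](O)[C@@]1(C)CO1 | intermediate
6 | (3R,4S)-6-[(tert-butyldiphenylsilyl)oxy]-3-methylhex-1-ene-3,4-diol | CC(C)(C)[Si](c1ccccc1)(c1ccccc1)OCC[C@H](O)[C@](C)(O)C=C | intermediate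
7 | (1R,3E)-1-[(4R,5S)-5-{2-[(tert-butyldiphenylsilyl)oxy]ethyl}-4-ethenyl-4-methyl-1,3-dioxolan-2-yl]hex-3-en-1-yl benzoate, both epimers at the acetal carbon | CC(C)(C)[Si](c1ccccc1)(c1ccccc1)OCC[C@@H]1OC(O[C@]1(C)C=C)[C@H](OC(=O)c1ccccc1)C/C=C/CC | intermediate
8 | (1R,3E)-1-[(2S,4S,5S)-4-acetyl-5-{2-[(tert-butyldiphenylsilyl)oxy]ethyl}oxolan-2-yl]hex-3-en-1-yl benzoate (all-cis ring C ketone; 6S,7S,9S,10R) | CC(C)(C)[Si](c1ccccc1)(c1ccccc1)OCC[C@@H]1O[C@H]([C@H](OC(=O)c2ccccc2)C/C=C/CC)C[C@@H]1C(C)=O | intermediate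
9 | (1R,3E)-1-[(2S,4R,5S)-4-acetyl-5-{2-[(tert-butyldiphenylsilyl)oxy]ethyl}oxolan-2-yl]hex-3-en-1-yl benzoate (acetyl trans to both side chains; 6S,7R,9S,10R) | CC(C)(C)[Si](c1ccccc1)(c1ccccc1)OCC[C@@H]1O[C@H]([C@H](OC(=O)c2ccccc2)C/C=C/CC)C[C@H]1C(C)=O | intermediate
10 | bicyclic trialkyloxonium ion: oxygen bonded to C6, C9 and C12, two fused five-membered rings, (S)-1-bromopropyl on C12 and benzoate on C10 both on the convex face (6S,7R,9S,10R,12R,13S) | CC(C)(C)[Si](c1ccccc1)(c1ccccc1)OCC[C@@H]1[O+]2[C@@H]([C@@H](Br)CC)C[C@@H](OC(=O)c3ccccc3)[C@@H]2C[C@H]1C(C)=O | intermediate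
11 | ring B oxocane carrying a trans-fused 2-phenyl-1,3-dioxolan-2-ylium ring on C9/C10 (6S,7R,9R,10R,12R,13S) | CC(C)(C)[Si](c1ccccc1)(c1ccccc1)OCC[C@@H]2O[C@@H]([C@@H](Br)CC)C[C@H]3[O+]=C(c4ccccc4)O[C@@H]3C[C@H]2C(C)=O | intermediate
12 | ring B oxocane (O on C6 and C12): 2-(silyloxy)ethyl at C6, acetyl at C7 (trans to it), benzoate at C9 and Br at C10 (cis), (S)-1-bromopropyl at C12 (trans to the C6 chain); 6S,7R,9R,10S,12R,13S | CC(C)(C)[Si](c1ccccc1)(c1ccccc1)OCC[C@@H]2O[C@@H]([C@@H](Br)CC)C[C@H](Br)[C@H](OC(=O)c1ccccc1)C[C@H]2C(C)=O | intermediate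
13 | as 12 with the C7 acetyl replaced by acetoxy (6S,7R,9R,10S,12R,13S) | CC(C)(C)[Si](c1ccccc1)(c1ccccc1)OCC[C@@H]2O[C@@H]([C@@H](Br)CC)C[C@H](Br)[C@H](OC(=O)c1ccccc1)C[C@H]2OC(C)=O | intermediate
14 | as 13 with free primary C4 hydroxyl | OCC[C@@H]1O[C@@H]([C@@H](Br)CC)C[C@H](Br)[C@H](OC(=O)c2ccccc2)C[C@H]1OC(C)=O | intermediate
15 | as 14 with C4 as aldehyde | O=CC[C@@H]1O[C@@H]([C@@H](Br)CC)C[C@H](Br)[C@H](OC(=O)c2ccccc2)C[C@H]1OC(C)=O | intermediate
16 | (3E)-enyne: C6 side chain CH2–CH=CH–C≡C–SiMe3 on the 7-acetoxy-9-benzoyloxy-10,13-dibromo oxocane | C[Si](C)(C)C#C/C=C/C[C@@H]1O[C@@H]([C@@H](Br)CC)C[C@H](Br)[C@H](OC(=O)c2ccccc2)C[C@H]1OC(C)=O | intermediate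
17 | (3S,4S)-trans-epoxide of 16 | C[Si](C)(C)C#C[C@@H]1O[C@H]1C[C@@H]2O[C@@H]([C@@H](Br)CC)C[C@H](Br)[C@H](OC(=O)c3ccccc3)C[C@H]2OC(C)=O | intermediate
18 | (3S,4S)-epoxide with free C7 and C9 hydroxyls and terminal alkyne | C#C[C@@H]1O[C@H]1C[C@@H]2O[C@@H]([C@@H](Br)CC)C[C@H](Br)[C@H](O)C[C@H]2O | intermediate
19 | (3S,4R,6S,7R,9R,10S,12R,13S)-10,13-dibromo-4,7:6,12-diepoxypentadec-1-yne-3,9-diol | C#C[C@H](O)[C@H]1C[C@@H]2O[C@@H]([C@@H](Br)CC)C[C@H](Br)[C@H](O)C[C@H]2O1 | intermediate
20 | (3R,4R,6S,7R,9R,10S,12R,13S)-3,10,13-tribromo-4,7:6,12-diepoxypentadec-1-yn-9-ol | C#C[C@@H](Br)[C@H]1C[C@@H]2O[C@@H]([C@@H](Br)CC)C[C@H](Br)[C@H](O)C[C@H]2O1 | intermediate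
21 | (3R,4R,6S,7R,9R,10S,12R,13S)-3,10,13-tribromo-4,7:6,12-diepoxypentadec-1-yn-9-yl acetate | C#C[C@@H](Br)[C@H]1C[C@@H]2O[C@@H]([C@@H](Br)CC)C[C@H](Br)[C@H](OC(C)=O)C[C@H]2O1 | target

Total step count: 15. Longest linear sequence: 14 steps (3 → 21, steps 2–15); aldehyde 2 is made in one step and joins at step 5.

Steps most likely to fail

Step 7 (proposed new method). The benzoate carbonyl may capture the bromonium ion itself (6-exo) instead of the ring C oxygen. Bromide may also open the dioxolanylium ion at C9 as well as C10, and chloride from the antimonate may be incorporated. The fallback sets out from 9 and comes back at 12, using only known reactions with isolated intermediates. K2CO3 in MeOH removes the benzoate to give the C10 alcohol F1. Boc2O and DMAP convert it into the tert-butyl carbonate F2. [Et2SBr][SbCl5Br] in MeNO2 then effects the known carbonate-terminated ring expansion, with loss of 2-methylpropene, to the trans-fused 9,10-cyclic carbonate of ring B F3. Methanolysis gives the trans-9,10-diol F4, and benzaldehyde dimethyl acetal with camphorsulfonic acid gives the benzylidene acetal F5. N-Bromosuccinimide in CCl4 (Hanessian–Hullar reaction) then opens F5 to the C9 benzoate/C10 bromide 12.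

Step 5 (key step). The neighbouring benzoate may trap the oxocarbenium ion as an acyloxonium ion so that the Prins closure stalls. Enolization of the α-acyloxy aldehyde during acetal formation may also erode the C10 configuration. The fallback sets out from 1 and 6 and comes back at 8; it carries the C10 oxygen through the cationic step as a non-participating ether. Enantioselective organocatalytic α-oxyamination of 1 with TEMPO (imidazolidinone catalyst, CuCl2, air) gives the (R)-2-(2,2,6,6-tetramethylpiperidin-1-yloxy) aldehyde F6. Acetalization with 6 and SnCl4 rearrangement give the all-cis ring C ketone with the aminoxy group at C10 F7. Zinc in acetic acid cleaves the N–O bond to the all-cis C10 alcohol F8, and benzoyl chloride in pyridine gives 8.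

Step 14. The Appel reagent may also activate the C9 hydroxyl, and SN2′ substitution to a bromoallene may erode site selectivity. The fallback sets out from 19 and comes back at 21; it changes the order so that bromination is the last step on a substrate with one hydroxyl group. Et3SiCl and imidazole at −78 °C silylate the propargylic hydroxyl to the C3 triethylsilyl ether F9. Ac2O, pyridine and DMAP give the C9 acetate F10. Pyridinium p-toluenesulfonate in MeOH removes the silyl group to the C3 alcohol C9 acetate F11, and PPh3/CBr4 then gives 21 directly.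

Further compounds
F1 | step 7 | ring C ketone 9 with free C10 hydroxyl in place of the benzoate (6S,7R,9S,10R) | CC(C)(C)[Si](c1ccccc1)(c1ccccc1)OCC[C@@H]1O[C@H]([C@H](O)C/C=C/CC)C[C@H]1C(C)=O
F2 | step 7 | C10 tert-butyl carbonate of F1 | CC(C)(C)[Si](c1ccccc1)(c1ccccc1)OCC[C@@H]1O[C@H]([C@H](OC(=O)OC(C)(C)C)C/C=C/CC)C[C@H]1C(C)=O
F3 | step 7 | ring B ketone with trans-fused 9,10-cyclic carbonate and C13 bromide (6S,7R,9R,10R,12R,13S) | CC(C)(C)[Si](c1ccccc1)(c1ccccc1)OCC[C@@H]2O[C@@H]([C@@H](Br)CC)C[C@H]3OC(=O)O[C@@H]3C[C@H]2C(C)=O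
F4 | step 7 | ring B ketone trans-9,10-diol (9R,10R) | CC(C)(C)[Si](c1ccccc1)(c1ccccc1)OCC[C@@H]2O[C@@H]([C@@H](Br)CC)C[C@@H](O)[C@H](O)C[C@H]2C(C)=O
F5 | step 7 | 9,10-O-benzylidene acetal of F4 (both epimers at the acetal carbon) | CC(C)(C)[Si](c1ccccc1)(c1ccccc1)OCC[C@@H]2O[C@@H]([C@@H](Br)CC)C[C@H]3OC(c4ccccc4)O[C@@H]3C[C@H]2C(C)=O
F6 | step 5 | (2R,4E)-2-[(2,2,6,6-tetramethylpiperidin-1-yl)oxy]hept-4-enal | O=C[C@H](ON1C(C)(C)CCCC1(C)C)C/C=C/CC
F7 | step 5 | all-cis ring C ketone with the tetramethylpiperidinyloxy group at C10 (6S,7S,9S,10R) | CC(C)(C)[Si](c1ccccc1)(c1ccccc1)OCC[C@@H]1O[C@H]([C@H](ON2C(C)(C)CCCC2(C)C)C/C=C/CC)C[C@@H]1C(C)=O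
F8 | step 5 | all-cis ring C ketone with free C10 hydroxyl (6S,7S,9S,10R) | CC(C)(C)[Si](c1ccccc1)(c1ccccc1)OCC[C@@H]1O[C@H]([C@H](O)C/C=C/CC)C[C@@H]1C(C)=O
F9 | step 14 | C3 triethylsilyl ether of diol 19 | C#C[C@H](O[Si](CC)(CC)CC)[C@H]1C[C@@H]2O[C@@H]([C@@H](Br)CC)C[C@H](Br)[C@H](O)C[C@H]2O1
F10 | step 14 | C3 triethylsilyl ether C9 acetate | C#C[C@H](O[Si](CC)(CC)CC)[C@H]1C[C@@H]2O[C@@H]([C@@H](Br)CC)C[C@H](Br)[C@H](OC(C)=O)C[C@H]2O1
F11 | step 14 | (3S)-propargylic alcohol C9 acetate | C#C[C@H](O)[C@H]1C[C@@H]2O[C@@H]([C@@H](Br)CC)C[C@H](Br)[C@H](OC(C)=O)C[C@H]2O1
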